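(All runs are simulated from invented constants, noise included.)

The clock comes first.

| setting | Friday's | Monday's | flask |
|---|---|---|---|
| starting material | 0.098 M | 0.15 M | 0.098 M |
| gas phase | 49 mM (held) | 49 mM (held) | 49 mM (held) |
| temperature | 25 °C | 25 °C | 25 °C |
| remark | the very flask that is asked about, followed so far | run made earlier |  |
| time |  |  | 2.0 d |

| run | time / h | target / % | starting material / % |
|---|---|---|---|
| Friday's | 6.00 | 25.9 | 55.8 |
| Friday's | 15.0 | 33.8 | 21.6 |
| Friday's | 20.0 | 39.5 | 12.3 |
| Friday's | 30.0 | 41.1 | 5.7 |
| Friday's | 40.0 | 41.2 | 1.6 |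
| Friday's | 50.0 | 42.1 | 0.4 |
| Monday's | 0.417 | 0.6 | 99.6 |
| Monday's | 1.00 | 5.2 | 93.6 |
| Monday's | 2.00 | 11.3 | 85.6 |
| Monday's | 3.00 | 16.6 | 78.2 |
| Monday's | 4.00 | 18.3 | 70.4 |
| Monday's | 6.00 | 25.1 | 57.2 |
| Monday's | 8.00 | 27.9 | 47.6 |

(each reading ± 1 percentage point)

- birch: at 2.0 d raise the temperature by 25 K, then wait 4.0 d
- oak: at 2.0 d add starting material, 50.0% of the amount charged, then wait 4.0 d
- cedar: change nothing and wait 4.0 d more
- larch: at 2.0 d take out 90% of the target then present, then wait 4.0 d

- target taken out counts as made
- the analysis behind the earlier runs scatters by 1 percentage point, standard deviation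
- at the start none of the gas phase is in solution
- additions bring no volume worth counting

1. target, in percent of the starting material first charged, at 2.0 d
2. the option that brings most further target ("none" if no option brings more than 2 percentage points) (birch / oak / cedar / larch / none)
3. target present, with what was taken out counted in, in percent of the starting material first charged, after oak
4. target present, with what was taken out counted in, in percent of the starting material first charged, after cedar

- Monday's run, charged with 0.15 M against Friday's 0.098 M, holds 57.2% of its starting material at 6.00 h, where Friday's run holds 55.8%, a gap of 1.4 percentage points against a scatter of 1 point, so I take the rate as first order in the starting material and fold the gas in solution, fed by the held gas phase, into one constant.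
- Friday's readings fall from 55.8% at 6.00 h to 12.3% at 20.0 h, which gives 0.108 h⁻¹, and this reading is k′, the pseudo-first-order constant, the fall of the logarithm of the starting material per unit time.
- Carried from 6.00 h to 2.0 d, k′ leaves 0.598% of the starting material in the asked flask, less than the 2 points that counts, so I leave cedar out and take the mean of the last 3 target readings of Friday's run as my reckoning for now, 41.5%.
- For oak, k′ leaves 0.00314% of the addition after 4.0 d, so with the same share going to target I reckon a gain of 21 points and a total of 62.5%.
- Larch and birch lie outside k′: my reckoning leaves 57.9% of the charge of the asked flask unaccounted for, and both runs stood at 25 °C, so I hold them open and commit to oak as the gain I can reckon.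
- The forecast gives 42% now, 63% after oak, 42% after cedar and oak as best, in its words “Oak is narrowly best, and safest if the plateau has another cause.”
- The flask gives 41.5% at 2.0 d, 62.5% after oak and 41.7% after cedar, and the best option is birch, bringing 27 points, more than the 22 points for larch, the 21 points for oak and the 0.15 points for cedar.

    gas phase ⇌ dissolved gas, rate k1*(csat - [dissolved gas]) (kL = 4.40 × 10⁻⁴ s⁻¹)
    starting material + dissolved gas → target (k = 7.50 × 10⁻⁴ M⁻¹ s⁻¹, Ea = 78.0 kJ mol⁻¹)
    2 dissolved gas → homo dimer (k = 9.40 × 10⁻⁴ M⁻¹ s⁻¹, Ea = 77.0 kJ mol⁻¹)
    target ⇌ isomer of the product (K = 1.40, k = 8.90 × 10⁻⁵ s⁻¹, Ea = 92.0 kJ mol⁻¹, ΔH = −36.0 kJ mol⁻¹)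
    (constants at 25 °C)

- At 48.0 h the asked flask holds 57.9% as isomer of the product and 0.55% as starting material.
- The neighbouring flask, the same charge read at 12 h, takes the same reckoning: k′ carries Friday's 55.8% down to 29.2%, and that neighbouring flask holds 29.9%.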